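**Retrosynthetic overview**

1. Target 31 ⇐ desilylation and Yamaguchi closure of the seven-membered lactone (O12–C16) of seco acid 28; the C16 carboxyl is the oxidised isopropenyl methyl group of limonene.
2. C11–C12 is the one ring bond that joins two oxygen-bearing carbons: the ring ketone C11 sits next to the quaternary lactone carbinol C12 (an α-ketol). One oxidation level down both are carbonyl carbons, so SmI2 ketyl coupling of the C11 aldehyde with the C12 methyl ketone in acyclic 25 closes the 14-membered carbocycle; the 2,5-trans-tetrahydrofuran (C4–O–C7) is the turn in the chain.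
3. Tetrahydrofuran ⇐ 5-exo opening of a C3–C4 Shi epoxide by the C7 hydroxyl; C7/C8 glycol ⇐ asymmetric Nozaki–Hiyama–Kishi coupling, Sharpless epoxidation, hydride opening.
4. Chain ⇐ (R)-limonene oxide (C1–C3, C12–C17, C20; periodate cleavage gives the C12 ketone and the C3 aldehyde), 2-bromopropene (C4, C5, C18), ethyl vinyl ether (C6, C7; Claisen, E C3=C4) and 4-bromopent-4-enenitrile (C8–C11, C19).
5. Ring order: tetrahydrofuran (step 9), 14-membered carbocycle (step 14), ε-lactone (step 17).

Key step: step 14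

Remark: cembrane numbering is used (C1 = ring CH carrying C15(=C17H2)–C16; C3 carbinol; C4 and C7 tetrahydrofuran carbons; C8 tertiary carbinol; C11 ketone; C12 lactone carbinol; C18, C19, C20 = methyls on C4, C8, C12); TBS = tert-butyldimethylsilyl, TBSO = its ether oxygen; commercial (+)-limonene 1,2-oxide is taken as the cis/trans mixture from (R)-limonene, and the target is taken to exist as the open γ-hydroxy ketone as drawn.

**Route**

Step 1
Reactants: 1 (+)-limonene 1,2-oxide (4R; cis/trans mixture)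
Product: 3 (3R)-6-oxo-3-(prop-1-en-2-yl)heptanal, via limonene-1,2-diol 2 (not isolated)
Conditions: H5IO6, THF/H2O, 0 °C to rt
Reagents that add atoms: water, O
Why: Either epoxide diastereomer is hydrolysed to the 1,2-diol and cleaved by periodate (glycol cleavage), which opens the six-membered ring to the C12 methyl ketone and the C3 aldehyde and leaves the isopropenyl group and the C1 stereocentre of (R)-limonene untouched.

Step 2
Reactants: 3 (3R)-6-oxo-3-(prop-1-en-2-yl)heptanal; 4 2-bromopropene
Product: 6 (5R)-7-hydroxy-8-methyl-5-(prop-1-en-2-yl)non-8-en-2-one (both carbinol epimers), via isopropenylchromium dichloride 5 (not isolated)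
Conditions: CrCl2, NiCl2 (cat.), DMF, rt
Reagents that add atoms: 2-bromopropene (4), CC(Br)=C
Why: Nozaki–Hiyama–Kishi reaction, in which the alkenylchromium reagent adds to the aldehyde only (the methyl ketone is inert) to give the 2-methylallylic alcohol needed for the Claisen rearrangement; the new C3 carbinol centre is formed as a mixture on purpose because step 4 destroys it.

Step 3
Reactants: 6 (5R)-7-hydroxy-8-methyl-5-(prop-1-en-2-yl)non-8-en-2-one
Product: 7 (5R)-2-methyl-7-(2-methyl-1,3-dioxolan-2-yl)-5-(prop-1-en-2-yl)hept-1-en-3-ol (both carbinol epimers)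
Conditions: ethylene glycol, PPTS (cat.), benzene, reflux (Dean–Stark)
Reagents that add atoms: ethylene glycol, OCCO
Why: Acid-catalysed ketalisation masks the C12 ketone, which must survive LiBH4 and i-Bu2AlH later and is released in step 13; the weak acid PPTS should leave the allylic alcohol intact.

Step 4
Reactants: 7 (5R)-2-methyl-7-(2-methyl-1,3-dioxolan-2-yl)-5-(prop-1-en-2-yl)hept-1-en-3-ol; 8 ethyl vinyl ether
Product: 10 (4E,7R)-4-methyl-9-(2-methyl-1,3-dioxolan-2-yl)-7-(prop-1-en-2-yl)non-4-enal, via allyl vinyl ether 9 (not isolated)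
Conditions: Hg(OAc)2 (cat.), NaOAc, ethyl vinyl ether, reflux; then toluene, 130 °C (sealed tube)
Reagents that add atoms: ethyl vinyl ether (8), C=COCC
Why: Mercury-catalysed transvinylation and Claisen rearrangement through a chair transition state with the C2 chain equatorial should give the E C3=C4 alkene, turn the former carbinol oxygen into the C7 aldehyde and add C6 and C7 in one operation.

Step 5
Reactants: 11 2,3-dibromopropene; 12 acetonitrile
Product: 14 4-bromopent-4-enenitrile, via lithioacetonitrile 13 (not isolated)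
Conditions: n-BuLi, MeCN, THF, −78 °C; then 2,3-dibromopropene, −78 °C to rt
Reagents that add atoms: acetonitrile (12), CC#N
Why: Lithioacetonitrile displaces the allylic bromide of 11 by SN2 substitution, while the vinylic bromide needed for step 6 is inert to the nucleophile.

Step 6
Reactants: 10 (4E,7R)-4-methyl-9-(2-methyl-1,3-dioxolan-2-yl)-7-(prop-1-en-2-yl)non-4-enal; 14 4-bromopent-4-enenitrile
Product: 16 (5R,8E,11R)-5-hydroxy-8-methyl-4-methylidene-13-(2-methyl-1,3-dioxolan-2-yl)-11-(prop-1-en-2-yl)tridec-8-enenitrile, via alkenylchromium dichloride 15 (not isolated)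
Conditions: CrCl2, NiCl2 (cat.), chiral oxazoline–sulfonamide ligand, Et3N, THF, rt
Reagents that add atoms: 4-bromopent-4-enenitrile (14), C=C(Br)CCC#N
Why: Asymmetric Nozaki–Hiyama–Kishi reaction, in which zerovalent nickel inserts into the vinyl bromide, transmetalation gives the alkenylchromium species bound to the chiral sulfonamide ligand, and its addition to the aldehyde sets the C7 carbinol (7R, by choice of the ligand enantiomer) with nitrile and ketal tolerated; residual 7S epimer is removed in step 7.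

Step 7
Reactants: 16 (7R)-allylic alcohol nitrile
Product: 17 3-[(2S)-2-[(1R,4E,7R)-1-hydroxy-4-methyl-9-(2-methyl-1,3-dioxolan-2-yl)-7-(prop-1-en-2-yl)non-4-en-1-yl]oxiran-2-yl]propanenitrile
Conditions: Ti(OiPr)4 (cat.), D-(−)-diisopropyl tartrate, t-BuOOH, 4 Å molecular sieves, CH2Cl2, −20 °C
Reagents that add atoms: tert-butyl hydroperoxide, CC(C)(C)OO
Why: Sharpless asymmetric epoxidation is hydroxyl-directed, so only the allylic C8=C19 alkene reacts (not C3=C4 or the isopropenyl group); with D-(−)-DIPT the 7R carbinol is the fast-reacting matched isomer and gives the erythro epoxy alcohol, which places the C8 oxygen on the face required for 8R, while any 7S epimer stays behind as unreacted allylic alcohol.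

Step 8
Reactants: 17 epoxy alcohol
Product: 18 (4R,5R,8E,11R)-4,5-dihydroxy-4,8-dimethyl-13-(2-methyl-1,3-dioxolan-2-yl)-11-(prop-1-en-2-yl)tridec-8-enenitrile
Conditions: LiBH4, THF, 0 °C to rt
Reagents that add atoms: none
Why: Borohydride opens the 2,2-disubstituted epoxide by SN2 attack at its unhindered CH2 terminus, which turns that carbon into the C19 methyl group and leaves the C8 oxygen in place (7R,8R glycol); LiBH4 does not reduce the nitrile.

Step 9
Reactants: 18 (7R,8R)-glycol nitrile
Product: 20 (4R)-4-hydroxy-4-[(2R,5R)-5-[(1S,3R)-1-hydroxy-5-(2-methyl-1,3-dioxolan-2-yl)-3-(prop-1-en-2-yl)pentyl]-5-methyloxolan-2-yl]pentanenitrile, via epoxide 19 (not isolated)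
Conditions: L-fructose-derived ketone catalyst of the Shi epoxidation, KHSO5 (as Oxone, 2KHSO5·KHSO4·K2SO4), K2CO3, Bu4NHSO4, MeCN/CH2(OMe)2/aqueous Na2B4O7 buffer, 0 °C; then CSA (cat.), CH2Cl2, 0 °C
Reagents that add atoms: potassium peroxymonosulfate (KHSO5), [K+].[O-]S(=O)(=O)OO
Why: Shi epoxidation (chiral dioxirane) attacks the electron-rich trisubstituted E alkene in preference to the 1,1-disubstituted isopropenyl group, and the L-fructose-derived catalyst should give the 3S,4S epoxide; acid then triggers 5-exo-tet opening at the tertiary carbon C4 by the C7 hydroxyl with inversion (4R), which closes the 2,5-trans-tetrahydrofuran and frees the 3S hydroxyl.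

Step 10
Reactants: 20 tetrahydrofuran diol
Product: 21 (4R)-4-(TBSO)-4-[(2R,5R)-5-[(1S,3R)-1-(TBSO)-5-(2-methyl-1,3-dioxolan-2-yl)-3-(prop-1-en-2-yl)pentyl]-5-methyloxolan-2-yl]pentanenitrile
Conditions: TBSOTf, 2,6-lutidine, CH2Cl2, 0 °C to rt
Reagents that add atoms: tert-butyldimethylsilyl triflate, CC(C)(C)[Si](C)(C)OS(=O)(=O)C(F)(F)F
Why: The silyl triflate silylates both the secondary C3 hydroxyl and the hindered tertiary C8 hydroxyl, which keeps C8–OH from forming a lactol with the later C11 aldehyde and C3–OH from competing in the lactonisation.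

Step 11
Reactants: 21 bis-TBS ether
Product: 22 (4R)-4-(TBSO)-4-[(2R,5R)-5-[(1S,3R)-1-(TBSO)-3-(3-hydroxyprop-1-en-2-yl)-5-(2-methyl-1,3-dioxolan-2-yl)pentyl]-5-methyloxolan-2-yl]pentanenitrile
Conditions: SeO2 (cat.), t-BuOOH, CH2Cl2, rt
Reagents that add atoms: selenium dioxide, O=[Se]=O (oxygen donor); tert-butyl hydroperoxide, CC(C)(C)OO (terminal oxidant)
Why: Selenium dioxide allylic oxidation (ene reaction, then 2,3-sigmatropic shift) of the only remaining alkene should hydroxylate the isopropenyl methyl group (C16) rather than the hindered C1 methine, with t-BuOOH reoxidising the selenium.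

Step 12
Reactants: 22 C16 allylic alcohol nitrile
Product: 24 (4R)-4-(TBSO)-4-[(2R,5R)-5-[(1S,3R)-1-(TBSO)-3-(3-hydroxyprop-1-en-2-yl)-5-(2-methyl-1,3-dioxolan-2-yl)pentyl]-5-methyloxolan-2-yl]pentanal, via aldimine 23 (not isolated)
Conditions: i-Bu2AlH, CH2Cl2, −78 °C; then aqueous potassium sodium tartrate, rt
Reagents that add atoms: water, O
Why: i-Bu2AlH adds once to the nitrile at low temperature to give the N-aluminio aldimine, which is hydrolysed on work-up to the C11 aldehyde; ketal and silyl ethers are inert and the free hydroxyl only consumes one equivalent of hydride.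

Step 13
Reactants: 24 ketal aldehyde
Product: 25 (4R)-4-(TBSO)-4-[(2R,5R)-5-[(1S,3R)-1-(TBSO)-3-(3-hydroxyprop-1-en-2-yl)-6-oxoheptyl]-5-methyloxolan-2-yl]pentanal
Conditions: PPTS, acetone/H2O, 50 °C
Reagents that add atoms: water, O
Why: Mild acid-catalysed ketal hydrolysis (exchange to acetone) releases the C12 methyl ketone, while the secondary and tertiary TBS ethers should be stable to PPTS.

Step 14
Reactants: 25 seco keto aldehyde
Product: 26 (1R,3S,4R,7R,8R,12R)-3,8-bis(TBSO)-4,7-epoxycembr-15(17)-ene-11,12,16-triol (both C11 epimers)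
Conditions: SmI2 (3 equiv), THF, rt, slow addition of 25 (final concentration about 1 mM); then aqueous NH4Cl
Reagents that add atoms: none
Why: SmI2 reduces the aldehyde (the more easily reduced carbonyl) to the C11 ketyl, which adds on the oxophilic trivalent samarium centre to the carbon of the coordinated C12 methyl ketone, and a second electron transfer gives the samarium cis-diolate of 26 that is protonated on work-up; both carbons are electrophilic carbonyl carbons before the step, so this is a reductive ketyl-radical union of like-polarity centres. The closest known reaction type is the intramolecular pinacol coupling of ω-keto aldehydes by low-valent metals (SmI2, low-valent titanium), a reaction type established for closing 14-membered carbocycles at exactly such a secondary/tertiary glycol. The ring closed is the 14-membered carbocycle (and with it the 13-membered ring through the tetrahydrofuran oxygen), by 14-exo-trig attack of the ketyl carbon on the ketone C=O. C11 becomes a carbinol centre that need not be controlled because step 15 converts both epimers into the same ketone, whereas the quaternary C12 centre is under substrate control: in the samarium-bridged transition state the two oxygens are tied cis and the chain, bent by the 2,5-trans-tetrahydrofuran and anchored at C1, is expected to place the C20 methyl group on the outside of the closing ring, which corresponds to 12R; this bias is the least secure element of the route, and 12-epimeric glycol can be returned to 25 by NaIO4 cleavage. The step needs reduction of the aldehyde and not the ketone (secured by working without HMPA, so that no C12 ketyl arises that could cyclise onto the C15=C17 alkene), ring closure rather than intermolecular coupling (secured by slow addition at high dilution and by the tetrahydrofuran turn in the middle of the chain), and tolerance of the silyl ethers, the 1,1-disubstituted alkene and the free primary alcohol, all of which are inert to SmI2.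

Step 15
Reactants: 26 macrocyclic triol
Product: 27 (1R,3S,4R,7R,8R,12R)-3,8-bis(TBSO)-4,7-epoxy-12-hydroxy-11-oxocembr-15(17)-en-16-al
Conditions: IBX, DMSO/THF, rt
Reagents that add atoms: none
Why: IBX oxidises the secondary C11 carbinol (both epimers to the same ketone) and the allylic C16 alcohol to the enal in one operation, leaves the tertiary C12 hydroxyl alone and is an oxidant that converts 1,2-diols to α-ketols without cleaving the C–C bond.

Step 16
Reactants: 27 keto enal
Product: 28 (1R,3S,4R,7R,8R,12R)-3,8-bis(TBSO)-4,7-epoxy-12-hydroxy-11-oxocembr-15(17)-en-16-oic acid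
Conditions: NaClO2, NaH2PO4, 2-methyl-2-butene, t-BuOH/H2O, rt
Reagents that add atoms: sodium chlorite, [Na+].[O-]Cl=O
Why: Pinnick oxidation converts the enal into the acrylic acid without touching the ketone, the tertiary α-hydroxy ketone or the silyl ethers, the alkene scavenger removing HOCl.

Step 17
Reactants: 28 seco acid
Product: 30 (1R,3S,4R,7R,8R,12R)-3,8-bis(TBSO)-4,7-epoxy-11-oxocembr-15(17)-en-16,12-olide, via mixed anhydride 29 (not isolated)
Conditions: 2,4,6-trichlorobenzoyl chloride, Et3N, THF, rt; then DMAP, toluene, 80 °C (high dilution)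
Reagents that add atoms: none
Why: Yamaguchi lactonisation, in which DMAP attacks the mixed anhydride and the acylpyridinium ion is captured by the only free hydroxyl, the tertiary C12–OH, in a 7-exo-trig closure of the ε-lactone (the C3 and C8 hydroxyls are silylated, so neither a δ-lactone nor a larger ring can form).

Step 18
Reactants: 30 bis-TBS lactone
Product: 31 CNP0266269.1, (1R,3S,4R,7R,8R,12R)-4,7-epoxy-3,8-dihydroxy-11-oxocembr-15(17)-en-16,12-olide
Conditions: HF·pyridine, pyridine/THF, 0 °C to rt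
Reagents that add atoms: none
Why: Acidic, weakly nucleophilic HF·pyridine cleaves both silyl ethers without adding to the α-methylene lactone or disturbing the α-acyloxy ketone, and no stereocentre is touched.

**Compound list**

1 | (+)-limonene 1,2-oxide, (4R)-1-methyl-4-(prop-1-en-2-yl)-7-oxabicyclo[4.1.0]heptane, cis/trans mixture | CC(=C)[C@@H]1CCC2(C)OC2C1 | starting material
2 | limonene-1,2-diol, (4R)-1-methyl-4-(prop-1-en-2-yl)cyclohexane-1,2-diol | CC(=C)[C@@H]1CCC(C)(O)C(O)C1 | intermediate
3 | (3R)-6-oxo-3-(prop-1-en-2-yl)heptanal | CC(=O)CC[C@H](CC=O)C(C)=C | intermediate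
4 | 2-bromopropene | CC(Br)=C | starting material
5 | prop-1-en-2-ylchromium dichloride | CC(=C)[Cr](Cl)Cl | intermediate
6 | (5R)-7-hydroxy-8-methyl-5-(prop-1-en-2-yl)non-8-en-2-one, both epimers at the carbinol (cembrane C3) | CC(=O)CC[C@H](CC(O)C(C)=C)C(C)=C | intermediate
7 | (5R)-2-methyl-7-(2-methyl-1,3-dioxolan-2-yl)-5-(prop-1-en-2-yl)hept-1-en-3-ol, both carbinol epimers | CC1(CC[C@H](CC(O)C(C)=C)C(C)=C)OCCO1 | intermediate
8 | ethyl vinyl ether | C=COCC | starting material
9 | vinyl ether of 7, 2-[(3R)-5-(ethenyloxy)-6-methyl-3-(prop-1-en-2-yl)hept-6-en-1-yl]-2-methyl-1,3-dioxolane | CC1(CC[C@H](CC(OC=C)C(C)=C)C(C)=C)OCCO1 | intermediate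
10 | (4E,7R)-4-methyl-9-(2-methyl-1,3-dioxolan-2-yl)-7-(prop-1-en-2-yl)non-4-enal | CC1(CC[C@H](C/C=C(\C)CCC=O)C(C)=C)OCCO1 | intermediate
11 | 2,3-dibromopropene | BrCC(Br)=C | starting material
12 | acetonitrile | CC#N | starting material
13 | lithioacetonitrile | [Li]CC#N | intermediate
14 | 4-bromopent-4-enenitrile | C=C(Br)CCC#N | intermediate
15 | (4-cyanobut-1-en-2-yl)chromium dichloride | N#CCCC(=C)[Cr](Cl)Cl | intermediate
16 | (5R,8E,11R)-5-hydroxy-8-methyl-4-methylidene-13-(2-methyl-1,3-dioxolan-2-yl)-11-(prop-1-en-2-yl)tridec-8-enenitrile | CC1(CC[C@H](C/C=C(\C)CC[C@@H](O)C(=C)CCC#N)C(C)=C)OCCO1 | intermediate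
17 | 3-[(2S)-2-[(1R,4E,7R)-1-hydroxy-4-methyl-9-(2-methyl-1,3-dioxolan-2-yl)-7-(prop-1-en-2-yl)non-4-en-1-yl]oxiran-2-yl]propanenitrile | CC1(CC[C@H](C/C=C(\C)CC[C@@H](O)[C@]2(CCC#N)CO2)C(C)=C)OCCO1 | intermediate
18 | (4R,5R,8E,11R)-4,5-dihydroxy-4,8-dimethyl-13-(2-methyl-1,3-dioxolan-2-yl)-11-(prop-1-en-2-yl)tridec-8-enenitrile | CC1(CC[C@H](C/C=C(\C)CC[C@@H](O)[C@](C)(O)CCC#N)C(C)=C)OCCO1 | intermediate
19 | (4R,5R)-4,5-dihydroxy-4-methyl-7-[(2S,3S)-2-methyl-3-[(2R)-4-(2-methyl-1,3-dioxolan-2-yl)-2-(prop-1-en-2-yl)butyl]oxiran-2-yl]heptanenitrile | CC1(CC[C@H](C[C@@H]2O[C@@]2(C)CC[C@@H](O)[C@](C)(O)CCC#N)C(C)=C)OCCO1 | intermediate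
20 | (4R)-4-hydroxy-4-[(2R,5R)-5-[(1S,3R)-1-hydroxy-5-(2-methyl-1,3-dioxolan-2-yl)-3-(prop-1-en-2-yl)pentyl]-5-methyloxolan-2-yl]pentanenitrile | CC1(CC[C@H](C[C@H](O)[C@@]2(C)CC[C@@H](O2)[C@](C)(O)CCC#N)C(C)=C)OCCO1 | intermediate
21 | bis-TBS ether of 20 (TBS on the C3 and C8 oxygens) | CC1(CC[C@H](C[C@H](O[Si](C)(C)C(C)(C)C)[C@@]2(C)CC[C@@H](O2)[C@](C)(O[Si](C)(C)C(C)(C)C)CCC#N)C(C)=C)OCCO1 | intermediate
22 | 21 with the isopropenyl methyl hydroxylated (3-hydroxyprop-1-en-2-yl group on C1; C16 alcohol) | CC1(CC[C@H](C[C@H](O[Si](C)(C)C(C)(C)C)[C@@]2(C)CC[C@@H](O2)[C@](C)(O[Si](C)(C)C(C)(C)C)CCC#N)C(=C)CO)OCCO1 | intermediate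
23 | aldimine of 24 (C11 as CH=NH) | CC1(CC[C@H](C[C@H](O[Si](C)(C)C(C)(C)C)[C@@]2(C)CC[C@@H](O2)[C@](C)(O[Si](C)(C)C(C)(C)C)CCC=N)C(=C)CO)OCCO1 | intermediate
24 | (4R)-4-(TBSO)-4-[(2R,5R)-5-[(1S,3R)-1-(TBSO)-3-(3-hydroxyprop-1-en-2-yl)-5-(2-methyl-1,3-dioxolan-2-yl)pentyl]-5-methyloxolan-2-yl]pentanal | CC1(CC[C@H](C[C@H](O[Si](C)(C)C(C)(C)C)[C@@]2(C)CC[C@@H](O2)[C@](C)(O[Si](C)(C)C(C)(C)C)CCC=O)C(=C)CO)OCCO1 | intermediate
25 | (4R)-4-(TBSO)-4-[(2R,5R)-5-[(1S,3R)-1-(TBSO)-3-(3-hydroxyprop-1-en-2-yl)-6-oxoheptyl]-5-methyloxolan-2-yl]pentanal | CC(=O)CC[C@H](C[C@H](O[Si](C)(C)C(C)(C)C)[C@@]1(C)CC[C@@H](O1)[C@](C)(O[Si](C)(C)C(C)(C)C)CCC=O)C(=C)CO | intermediate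
26 | (1R,3S,4R,7R,8R,12R)-3,8-bis(TBSO)-4,7-epoxycembr-15(17)-ene-11,12,16-triol, both C11 epimers | C[C@@]1(O)CC[C@H](C[C@H](O[Si](C)(C)C(C)(C)C)[C@@]2(C)CC[C@@H](O2)[C@](C)(O[Si](C)(C)C(C)(C)C)CCC1O)C(=C)CO | intermediate
27 | (1R,3S,4R,7R,8R,12R)-3,8-bis(TBSO)-4,7-epoxy-12-hydroxy-11-oxocembr-15(17)-en-16-al | C[C@@]1(O)CC[C@H](C[C@H](O[Si](C)(C)C(C)(C)C)[C@@]2(C)CC[C@@H](O2)[C@](C)(O[Si](C)(C)C(C)(C)C)CCC1=O)C(=C)C=O | intermediate
28 | (1R,3S,4R,7R,8R,12R)-3,8-bis(TBSO)-4,7-epoxy-12-hydroxy-11-oxocembr-15(17)-en-16-oic acid | C[C@@]1(O)CC[C@H](C[C@H](O[Si](C)(C)C(C)(C)C)[C@@]2(C)CC[C@@H](O2)[C@](C)(O[Si](C)(C)C(C)(C)C)CCC1=O)C(=C)C(=O)O | intermediate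
29 | mixed anhydride of 28 with 2,4,6-trichlorobenzoic acid | C[C@@]1(O)CC[C@H](C[C@H](O[Si](C)(C)C(C)(C)C)[C@@]2(C)CC[C@@H](O2)[C@](C)(O[Si](C)(C)C(C)(C)C)CCC1=O)C(=C)C(=O)OC(=O)c1c(Cl)cc(Cl)cc1Cl | intermediate
30 | (1R,3S,4R,7R,8R,12R)-3,8-bis(TBSO)-4,7-epoxy-11-oxocembr-15(17)-en-16,12-olide | C=C1C(=O)O[C@]2(C)CC[C@@H]1C[C@H](O[Si](C)(C)C(C)(C)C)[C@@]1(C)CC[C@@H](O1)[C@](C)(O[Si](C)(C)C(C)(C)C)CCC2=O | intermediate
31 | CNP0266269.1, (1R,3S,4R,7R,8R,12R)-4,7-epoxy-3,8-dihydroxy-11-oxocembr-15(17)-en-16,12-olide | C=C1C(=O)O[C@]2(C)CC[C@@H]1C[C@H](O)[C@@]1(C)CC[C@@H](O1)[C@](C)(O)CCC2=O | target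

**Step count and risks**

Total step count: 18. Longest linear sequence: 17 steps (steps 1–4 and 6–18; step 5 makes side fragment 14).

Steps most likely to fail:

1. Step 14 (ketyl ring closure). What may go wrong: insufficient facial selectivity at the ketone carbon C12, or intermolecular coupling and simple aldehyde reduction outrunning the slow 14-membered ring closure. Within the route, glycol of the wrong C12 configuration can be cleaved with NaIO4 back to 25 and resubmitted. The fallback replaces the reductive coupling by an alkenylchromium ring closure followed by reagent-controlled oxygenation of C12; it sets out from 21 and comes back at 26. PPTS in aqueous acetone releases the ketone to give keto nitrile F1. Kinetic deprotonation with KN(SiMe3)2 at −78 °C and trapping with PhNTf2 gives terminal enol triflate F2. i-Bu2AlH at −78 °C reduces the nitrile to triflate aldehyde F3. An intramolecular Nozaki–Hiyama–Kishi reaction (CrCl2, NiCl2 cat., DMSO/THF, high dilution) forms the C11–C12 bond and gives 14-membered allylic alcohol F4, with C12 as an exocyclic methylene carbon and C11 as a mixture of epimers. Sharpless epoxidation with Ti(OiPr)4, D-(−)-DIPT and t-BuOOH, run as a kinetic resolution, should convert the 11R epimer into spiro epoxy alcohol F5 (the 11S epimer can be returned by oxidation to the enone and CBS reduction). LiBH4 opens the epoxide at its CH2 terminus to give glycol F6, in which the C20 methyl group and the 12R carbinol are set by the tartrate. SeO2/t-BuOOH as in step 11 then gives 26 as its 11R epimer.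

2. Step 17 (lactonisation). What may go wrong: acylation of the hindered tertiary hydroxyl next to the ketone is slower than oligomerisation or decomposition of the activated acid, and base may trigger α-ketol rearrangement. The fallback lactonises before the ketone exists; it sets out from 26 and comes back at 30. MnO2 oxidises only the allylic C16 alcohol to give enal glycol F7. Pinnick oxidation gives acid glycol F8. Yamaguchi lactonisation should then close the seven-membered ring on O12 to give hydroxy lactone F9; closure on the secondary O11 would need an eight-membered ring, and the tertiary hydroxyl is not deactivated by a neighbouring carbonyl. IBX oxidation of the remaining C11 carbinol gives 30.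

3. Step 11 (allylic oxidation). What may go wrong: ene abstraction of the C1 methine hydrogen, which would put oxygen on C1, or over-oxidation to the enal. The fallback sets out from 21 and comes back at 22. Ene-type chlorination with HOCl generated from Ca(OCl)2 and CO2 in CH2Cl2/H2O gives allylic chloride F10. CsOAc in DMF displaces chloride to give allylic acetate F11. K2CO3 in MeOH removes the acetyl group to give 22.

Further compounds
F1 | step 14 | keto nitrile (21 without the ketal) | CC(=O)CC[C@H](C[C@H](O[Si](C)(C)C(C)(C)C)[C@@]1(C)CC[C@@H](O1)[C@](C)(O[Si](C)(C)C(C)(C)C)CCC#N)C(C)=C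
F2 | step 14 | terminal enol triflate of F1 at C12 | C=C(OS(=O)(=O)C(F)(F)F)CC[C@H](C[C@H](O[Si](C)(C)C(C)(C)C)[C@@]1(C)CC[C@@H](O1)[C@](C)(O[Si](C)(C)C(C)(C)C)CCC#N)C(C)=C
F3 | step 14 | triflate aldehyde (C11 aldehyde) | C=C(OS(=O)(=O)C(F)(F)F)CC[C@H](C[C@H](O[Si](C)(C)C(C)(C)C)[C@@]1(C)CC[C@@H](O1)[C@](C)(O[Si](C)(C)C(C)(C)C)CCC=O)C(C)=C
F4 | step 14 | 14-membered allylic alcohol, 12-methylidene, C11 epimers | C=C1CC[C@H](C[C@H](O[Si](C)(C)C(C)(C)C)[C@@]2(C)CC[C@@H](O2)[C@](C)(O[Si](C)(C)C(C)(C)C)CCC1O)C(C)=C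
F5 | step 14 | (11R)-spiro epoxy alcohol (12,20-epoxide) | C1O[C@@]12CC[C@H](C[C@H](O[Si](C)(C)C(C)(C)C)[C@@]3(C)CC[C@@H](O3)[C@](C)(O[Si](C)(C)C(C)(C)C)CC[C@H]2O)C(C)=C
F6 | step 14 | (11R,12R)-glycol with the isopropenyl group | C[C@@]1(O)CC[C@H](C[C@H](O[Si](C)(C)C(C)(C)C)[C@@]2(C)CC[C@@H](O2)[C@](C)(O[Si](C)(C)C(C)(C)C)CC[C@H]1O)C(C)=C
F7 | step 17 | enal glycol (C16 aldehyde, 11,12-diol) | C[C@@]1(O)CC[C@H](C[C@H](O[Si](C)(C)C(C)(C)C)[C@@]2(C)CC[C@@H](O2)[C@](C)(O[Si](C)(C)C(C)(C)C)CCC1O)C(=C)C=O
F8 | step 17 | acid glycol (C16 acid, 11,12-diol) | C[C@@]1(O)CC[C@H](C[C@H](O[Si](C)(C)C(C)(C)C)[C@@]2(C)CC[C@@H](O2)[C@](C)(O[Si](C)(C)C(C)(C)C)CCC1O)C(=C)C(=O)O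
F9 | step 17 | 11-hydroxy lactone (16,12-olide, C11 carbinol) | C=C1C(=O)O[C@]2(C)CC[C@@H]1C[C@H](O[Si](C)(C)C(C)(C)C)[C@@]1(C)CC[C@@H](O1)[C@](C)(O[Si](C)(C)C(C)(C)C)CCC2O
F10 | step 11 | allylic chloride (C16 chloride) | CC1(CC[C@H](C[C@H](O[Si](C)(C)C(C)(C)C)[C@@]2(C)CC[C@@H](O2)[C@](C)(O[Si](C)(C)C(C)(C)C)CCC#N)C(=C)CCl)OCCO1
F11 | step 11 | allylic acetate (C16 acetate) | CC1(CC[C@H](C[C@H](O[Si](C)(C)C(C)(C)C)[C@@]2(C)CC[C@@H](O2)[C@](C)(O[Si](C)(C)C(C)(C)C)CCC#N)C(=C)COC(C)=O)OCCO1
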